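**Retrosynthetic overview**
- The target comes from acetylation of a 2,3-cis-diol acid; the diol comes from C2 enolate hydroxylation and bulky-hydride reduction of a 4,4-dimethyl-3-ketone (ring A is adjusted last).
- The trans-fused gem-dimethyl ketone comes from reductive methylation of a 4-methyl-Δ4-3-ketone, itself from 1,2-hydrogenation of a cross-conjugated cyclohexadienone.
- Key disconnection C9–C10: the dienone comes from a 2,4-dimethylphenol carrying a meta-tethered allylic carbonate. An enantioselective palladium-catalysed dearomative allylic alkylation at the para carbon closes ring B and sets C9, C10 and the Δ7 olefin in one step.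
- The cyclisation precursor comes from a benzylic zinc reagent (3-acetoxy-2-methylbenzoic acid: C–H methylation, reduction, chlorination) and a ten-carbon enal (SeO2 oxidation of geranyl acetate).
- Ring order: ring A is bought as the arene; ring B is the only ring formed.

Assumption: locants follow labdane numbering (C1–C17) and configurations are given as CIP descriptors.
Assumption: the (R,R) enantiomer of the DACH-phenyl Trost ligand is taken to give the (9R,10S) series; if the sense is opposite, the (S,S) ligand is used with no other change.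
Assumption: 3-acetoxy-2-methylbenzoic acid and geranyl acetate are bought as bulk commercial materials.

**Route**

Step 1
Reactants: 1 3-acetoxy-2-methylbenzoic acid
Product: 2 3-acetoxy-2,6-dimethylbenzoic acid
Conditions: Pd(OAc)2 (10 mol%), MeB(OH)2 (3 equiv), Ag2CO3 (1 equiv), K2HPO4, benzoquinone (0.5 equiv), t-BuOH, 100 °C
Reagents that add atoms: methylboronic acid, CB(O)O
Why: carboxylate-directed ortho C–H methylation on divalent palladium (cyclopalladation, transmetalation from boron, reductive elimination, reoxidation by Ag2CO3); only one ortho C–H is free, so the regiochemistry is fixed and no stereocentre is involved.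

Step 2
Reactants: 2 3-acetoxy-2,6-dimethylbenzoic acid
Product: 3 3-(hydroxymethyl)-2,4-dimethylphenyl acetate
Conditions: BH3·SMe2, THF, 0 °C to rt; aqueous work-up
Reagents that add atoms: none
Why: chemoselective borane reduction of a carboxylic acid (acyloxyborane pathway) in the presence of the much less reactive aryl ester.

Step 3
Reactants: 3 3-(hydroxymethyl)-2,4-dimethylphenyl acetate
Product: 4 3-(chloromethyl)-2,4-dimethylphenyl acetate
Conditions: SOCl2, DMF (cat.), CH2Cl2, 0 °C
Reagents that add atoms: thionyl chloride, O=S(Cl)Cl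
Why: chlorodehydroxylation through the chlorosulfite; the electron-rich benzylic position reacts cleanly and the aryl acetate is inert.

Step 4
Reactants: 5 geranyl acetate [(2E)-3,7-dimethylocta-2,6-dien-1-yl acetate]
Product: 6 (2E,6E)-8-acetoxy-2,6-dimethylocta-2,6-dienal
Conditions: SeO2 (1.1 equiv), 95% EtOH, reflux
Reagents that add atoms: selenium dioxide, O=[Se]=O
Why: Riley allylic oxidation (ene reaction then 2,3-sigmatropic shift) attacks the (E)-methyl of the electron-richer terminal olefin and gives the E-enal, which fixes the E geometry of the future C8=C9 bond.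

Step 5
Reactants: 4 3-(chloromethyl)-2,4-dimethylphenyl acetate; 6 (2E,6E)-8-acetoxy-2,6-dimethylocta-2,6-dienal
Product: 9 racemic (2E,6E)-9-(3-acetoxy-2,6-dimethylphenyl)-8-(methoxycarbonyloxy)-3,7-dimethylnona-2,6-dien-1-yl acetate, via benzylzinc chloride 7 (not isolated), via zinc alkoxide 8 (not isolated)
Conditions: Zn dust, LiCl, THF, 25 °C; then 6, 0 °C to rt; then ClCO2Me, 0 °C
Reagents that add atoms: methyl chloroformate, COC(=O)Cl
Why: LiCl-mediated zinc insertion gives an ester-tolerant benzylic zinc reagent that adds 1,2 to the enal (organozinc carbonyl addition) and the zinc alkoxide is acylated in the same flask; the C7 carbinol centre is racemic and is erased in step 6.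

Step 6
Reactants: 9 racemic (2E,6E)-9-(3-acetoxy-2,6-dimethylphenyl)-8-(methoxycarbonyloxy)-3,7-dimethylnona-2,6-dien-1-yl acetate
Product: 12 (9R,10S)-15-hydroxy-19-norlabda-1,4,7,13E-tetraen-3-one, via phenol carbonate 10 (not isolated), via dienone acetate 11 (not isolated)
Conditions: pyrrolidine (1.0 equiv), THF, 0 °C; then Pd2(dba)3·CHCl3 (5 mol%), (R,R)-DACH-phenyl Trost ligand (15 mol%), THF (0.02 M), 0 °C to rt; then K2CO3, MeOH, 0 °C
Reagents that add atoms: none
Why: Proposed new method: after aminolysis of the aryl acetate, zerovalent palladium ionises the allylic carbonate (the released methoxide deprotonates the phenol), the 2-methyl-1,3-dialkyl π-allyl complex isomerises syn to anti at C7 by η3–η1–η3 slippage, and the phenoxide para carbon (C10, bearing the methyl) attacks C9 anti to palladium to close ring B as a cyclohexene and give the 4,4-disubstituted cyclohexa-2,5-dienone. Attack at C7 would give a four-membered ring, O-attack is geometrically impossible, and ortho attack would give the less stable linear dienone and is reversible. C11 stays syn on the allyl (from the E olefin) and the fused transition state forces the C10 methyl axial on ring B, so the side chain ends cis to the methyl. The chiral ligand selects the allyl face (9R,10S), with both carbonate enantiomers funnelled through π-allyl complexes that interconvert by palladium–palladium displacement faster than the slow ring closure (dynamic kinetic asymmetric transformation). Closest known reaction types: palladium-catalysed intramolecular allylic dearomatisation of phenols (Tsuji–Trost ipso-alkylation) and palladium-catalysed asymmetric dearomative cyclisation of para-methylphenols to angular-methyl dienones; the final acetate methanolysis is ordinary transesterification.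

Step 7
Reactants: 12 (9R,10S)-15-hydroxy-19-norlabda-1,4,7,13E-tetraen-3-one
Product: 13 (9R,10S)-15-hydroxy-19-norlabda-4,7,13E-trien-3-one
Conditions: H2 (1 atm), RhCl(PPh3)3 (5 mol%), benzene–EtOH, rt
Reagents that add atoms: none
Why: homogeneous hydrogenation with RhCl(PPh3)3 reduces only the disubstituted C1=C2 bond of a 1,4-dien-3-one and leaves the tetrasubstituted C4=C5 and the trisubstituted C7=C8 and C13=C14 bonds; no stereocentre is formed.

Step 8
Reactants: 13 (9R,10S)-15-hydroxy-19-norlabda-4,7,13E-trien-3-one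
Product: 15 (5S,9R,10S)-15-hydroxylabda-7,13E-dien-3-one, via dilithium enolate 14 (not isolated)
Conditions: Li (2.2 equiv), NH3(l)–THF, −78 °C; then MeI, −78 to −33 °C; NH4Cl
Reagents that add atoms: iodomethane, CI
Why: Stork reductive alkylation (dissolving-metal enone reduction): the C5 carbanion is protonated axially, anti to the C10 methyl, giving the trans ring fusion (5S), and the regiodefined C3–C4 enolate is C-methylated to the gem-dimethyl group; the side-chain hydroxyl supplies the single proton equivalent.

Step 9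
Reactants: 15 (5S,9R,10S)-15-hydroxylabda-7,13E-dien-3-one
Product: 17 (5S,9R,10S)-3-oxolabda-7,13E-dien-15-oic acid, via keto enal 16 (not isolated)
Conditions: MnO2, CH2Cl2, rt; filter; then NaClO2, NaH2PO4, 2-methyl-2-butene, t-BuOH–H2O, rt
Reagents that add atoms: sodium chlorite, [Na+].[O-]Cl=O
Why: allylic-selective MnO2 oxidation followed by Pinnick oxidation, with 2-methyl-2-butene scavenging HOCl; the 13E geometry is retained and no stereocentre is touched.

Step 10
Reactants: 17 (5S,9R,10S)-3-oxolabda-7,13E-dien-15-oic acid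
Product: 19 (2S,5S,9R,10S)-2-hydroxy-3-oxolabda-7,13E-dien-15-oic acid, via dipotassium enolate 18 (not isolated)
Conditions: KN(SiMe3)2 (2.3 equiv), THF, −78 °C; then 2-(phenylsulfonyl)-3-phenyloxaziridine, −78 °C; dilute HCl
Reagents that add atoms: 2-(phenylsulfonyl)-3-phenyloxaziridine, O=S(=O)(N1OC1c1ccccc1)c1ccccc1
Why: Davis enolate hydroxylation: C4 is quaternary so only the C2 enolate can form, and oxygen is delivered to the face anti to the axial C10 and C4 methyls to give the equatorial 2-hydroxyl (2S), which is also the thermodynamic epimer.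

Step 11
Reactants: 19 (2S,5S,9R,10S)-2-hydroxy-3-oxolabda-7,13E-dien-15-oic acid
Product: 20 (2S,3R,5S,9R,10S)-2,3-dihydroxylabda-7,13E-dien-15-oic acid
Conditions: LiBH(s-Bu)3 (4 equiv), THF, −78 to 0 °C; NaOH, H2O2; acidify
Reagents that add atoms: none
Why: the bulky trialkylborohydride avoids the 1,3-diaxial hydrogens and attacks the C3 carbonyl along the equatorial trajectory, as is established for 4,4-dimethyl-3-oxo terpenoids, giving the axial 3-hydroxyl cis to the 2-hydroxyl (3R).

Step 12
Reactants: 20 (2S,3R,5S,9R,10S)-2,3-dihydroxylabda-7,13E-dien-15-oic acid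
Product: 22 (2S,3R,5S,9R,10S)-2,3-diacetoxylabda-7,13E-dien-15-oic acid, via mixed anhydride 21 (not isolated)
Conditions: Ac2O, pyridine, DMAP (cat.), rt to 40 °C; then H2O–THF, NaHCO3; acidify
Reagents that add atoms: acetic anhydride, CC(=O)OC(C)=O
Why: DMAP-catalysed acylation of both secondary hydroxyls (the axial neopentyl 3-hydroxyl needs DMAP), while the carboxyl forms a mixed anhydride that is hydrolysed at its acetyl carbonyl on aqueous work-up; no stereocentre changes.

**Compound list**
1 | 3-acetoxy-2-methylbenzoic acid | CC(=O)Oc1cccc(C(=O)O)c1C | starting material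
2 | 3-acetoxy-2,6-dimethylbenzoic acid | CC(=O)Oc1ccc(C)c(C(=O)O)c1C | intermediate
3 | 3-(hydroxymethyl)-2,4-dimethylphenyl acetate | CC(=O)Oc1ccc(C)c(CO)c1C | intermediate
4 | 3-(chloromethyl)-2,4-dimethylphenyl acetate | CC(=O)Oc1ccc(C)c(CCl)c1C | intermediate
5 | geranyl acetate | CC(C)=CCC/C(C)=C/COC(C)=O | starting material
6 | (2E,6E)-8-acetoxy-2,6-dimethylocta-2,6-dienal | O=C/C(C)=C/CC/C(C)=C/COC(C)=O | intermediate
7 | (3-acetoxy-2,6-dimethylbenzyl)zinc chloride | CC(=O)Oc1ccc(C)c(C[Zn]Cl)c1C | intermediate
8 | chlorozinc alkoxide of racemic (2E,6E)-9-(3-acetoxy-2,6-dimethylphenyl)-8-hydroxy-3,7-dimethylnona-2,6-dien-1-yl acetate | CC(=O)Oc1ccc(C)c(CC(O[Zn]Cl)/C(C)=C/CC/C(C)=C/COC(C)=O)c1C | intermediate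
9 | racemic (2E,6E)-9-(3-acetoxy-2,6-dimethylphenyl)-8-(methoxycarbonyloxy)-3,7-dimethylnona-2,6-dien-1-yl acetate | CC(=O)Oc1ccc(C)c(CC(OC(=O)OC)/C(C)=C/CC/C(C)=C/COC(C)=O)c1C | intermediate
10 | racemic (2E,6E)-9-(3-hydroxy-2,6-dimethylphenyl)-8-(methoxycarbonyloxy)-3,7-dimethylnona-2,6-dien-1-yl acetate | Oc1ccc(C)c(CC(OC(=O)OC)/C(C)=C/CC/C(C)=C/COC(C)=O)c1C | intermediate
11 | (9R,10S)-15-acetoxy-19-norlabda-1,4,7,13E-tetraen-3-one | O=C1C=C[C@@]2(C)[C@H](CC/C(C)=C/COC(C)=O)C(C)=CCC2=C1C | intermediate
12 | (9R,10S)-15-hydroxy-19-norlabda-1,4,7,13E-tetraen-3-one | O=C1C=C[C@@]2(C)[C@H](CC/C(C)=C/CO)C(C)=CCC2=C1C | intermediate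
13 | (9R,10S)-15-hydroxy-19-norlabda-4,7,13E-trien-3-one | O=C1CC[C@@]2(C)[C@H](CC/C(C)=C/CO)C(C)=CCC2=C1C | intermediate
14 | dilithium salt (C3–C4 enolate and C15 alkoxide) of (5S,9R,10S)-15-hydroxy-19-norlabda-7,13E-dien-3-one | [Li]OC=1CC[C@@]2(C)[C@H](CC/C(C)=C/CO[Li])C(C)=CC[C@@H]2C=1C | intermediate
15 | (5S,9R,10S)-15-hydroxylabda-7,13E-dien-3-one | O=C1CC[C@@]2(C)[C@H](CC/C(C)=C/CO)C(C)=CC[C@@H]2C1(C)C | intermediate
16 | (5S,9R,10S)-3-oxolabda-7,13E-dien-15-al | O=C1CC[C@@]2(C)[C@H](CC/C(C)=C/C=O)C(C)=CC[C@@H]2C1(C)C | intermediate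
17 | (5S,9R,10S)-3-oxolabda-7,13E-dien-15-oic acid | O=C1CC[C@@]2(C)[C@H](CC/C(C)=C/C(=O)O)C(C)=CC[C@@H]2C1(C)C | intermediate
18 | dipotassium salt (C2–C3 enolate and carboxylate) of 17 | [K]OC1=CC[C@@]2(C)[C@H](CC/C(C)=C/C(=O)O[K])C(C)=CC[C@@H]2C1(C)C | intermediate
19 | (2S,5S,9R,10S)-2-hydroxy-3-oxolabda-7,13E-dien-15-oic acid | O[C@H]1C[C@@]2(C)[C@H](CC/C(C)=C/C(=O)O)C(C)=CC[C@@H]2C(C)(C)C1=O | intermediate
20 | (2S,3R,5S,9R,10S)-2,3-dihydroxylabda-7,13E-dien-15-oic acid | O[C@H]1C[C@@]2(C)[C@H](CC/C(C)=C/C(=O)O)C(C)=CC[C@@H]2C(C)(C)[C@H]1O | intermediate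
21 | acetic (2S,3R,5S,9R,10S)-2,3-diacetoxylabda-7,13E-dien-15-oic anhydride | CC(=O)O[C@H]1C[C@@]2(C)[C@H](CC/C(C)=C/C(=O)OC(C)=O)C(C)=CC[C@@H]2C(C)(C)[C@H]1OC(C)=O | intermediate
22 | (2S,3R,5S,9R,10S)-2,3-diacetoxylabda-7,13E-dien-15-oic acid (CNP0321684.1) | CC(=O)O[C@H]1C[C@@]2(C)[C@H](CC/C(C)=C/C(=O)O)C(C)=CC[C@@H]2C(C)(C)[C@H]1OC(C)=O | target

**Totals**
Total step count: 12. Longest linear sequence: 11 steps (steps 1–3 and 5–12); step 4 is a one-step side branch.

**Steps most likely to fail**

Step 6 is the main risk: enantioconvergence of the racemic carbonate, para versus ortho attack, and β-hydride loss from the π-allyl complex are all untested. The fallback moves the stereochemical control from the catalyst to chirality transfer. It sets out from zinc alkoxide 8, which is quenched with aqueous NH4Cl instead of methyl chloroformate to give the racemic allylic alcohol F1. Dess–Martin periodinane gives the enone F2. (S)-Me-CBS oxazaborolidine with BH3·SMe2, the alkenyl group acting as the large group, gives the (R)-allylic alcohol F3. ClCO2Me and pyridine give the (R)-carbonate F4. Pyrrolidine frees the (R)-phenol carbonate F5, which achiral Pd(PPh3)4 at low loading (2 mol%, to suppress palladium–palladium exchange) cyclises stereospecifically: ionisation with inversion, then C-attack with inversion, so C10 enters C9 on the face the carbonate left at C7. This gives dienone acetate 11, and K2CO3 in MeOH converts it to 12, where the route is rejoined.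

Step 8 may suffer over-reduction, allylic C–O cleavage or conjugate deprotonation under dissolving-metal conditions. The fallback replaces electron transfer by hydride conjugate reduction. It sets out from enone 13: Me3SiCl/Et3N followed by [(Ph3P)CuH]6 and Me3SiCl gives the bis(trimethylsilyl) enol ether F6, with hydride delivered to C5 anti to the C10 methyl (a chiral bisphosphine copper hydride can enforce this face if needed). MeLi in THF releases the lithium enolate F7, MeI gives the silyl-protected ketone F8, and aqueous citric acid removes the silyl ether to return to 15.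

Step 11 depends on the bulky hydride attacking the face next to the axial C4 methyl when an equatorial 2-oxygen is also present; the trans-diol is the likely by-product. The fallback switches from reagent-steric control to catalyst control. It sets out from 19 and uses asymmetric transfer hydrogenation with RuCl(TsDPEN)(p-cymene) in HCO2H–Et3N, choosing the catalyst enantiomer that delivers hydride to the hindered face, and returns directly to 20; it makes no new compound (F0).

**Further compounds**
F1 | step 6 | racemic (2E,6E)-9-(3-acetoxy-2,6-dimethylphenyl)-8-hydroxy-3,7-dimethylnona-2,6-dien-1-yl acetate | CC(=O)Oc1ccc(C)c(CC(O)/C(C)=C/CC/C(C)=C/COC(C)=O)c1C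
F2 | step 6 | (2E,6E)-9-(3-acetoxy-2,6-dimethylphenyl)-3,7-dimethyl-8-oxonona-2,6-dien-1-yl acetate | CC(=O)Oc1ccc(C)c(CC(=O)/C(C)=C/CC/C(C)=C/COC(C)=O)c1C
F3 | step 6 | (2E,6E,8R)-9-(3-acetoxy-2,6-dimethylphenyl)-8-hydroxy-3,7-dimethylnona-2,6-dien-1-yl acetate | CC(=O)Oc1ccc(C)c(C[C@@H](O)/C(C)=C/CC/C(C)=C/COC(C)=O)c1C
F4 | step 6 | (2E,6E,8R)-9-(3-acetoxy-2,6-dimethylphenyl)-8-(methoxycarbonyloxy)-3,7-dimethylnona-2,6-dien-1-yl acetate | CC(=O)Oc1ccc(C)c(C[C@@H](OC(=O)OC)/C(C)=C/CC/C(C)=C/COC(C)=O)c1C
F5 | step 6 | (2E,6E,8R)-9-(3-hydroxy-2,6-dimethylphenyl)-8-(methoxycarbonyloxy)-3,7-dimethylnona-2,6-dien-1-yl acetate | Oc1ccc(C)c(C[C@@H](OC(=O)OC)/C(C)=C/CC/C(C)=C/COC(C)=O)c1C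
F6 | step 8 | (5S,9R,10S)-3,15-bis(trimethylsilyloxy)-19-norlabda-3,7,13E-triene | C[Si](C)(C)OC=1CC[C@@]2(C)[C@H](CC/C(C)=C/CO[Si](C)(C)C)C(C)=CC[C@@H]2C=1C
F7 | step 8 | lithium C3–C4 enolate of (5S,9R,10S)-15-(trimethylsilyloxy)-19-norlabda-7,13E-dien-3-one | [Li]OC=1CC[C@@]2(C)[C@H](CC/C(C)=C/CO[Si](C)(C)C)C(C)=CC[C@@H]2C=1C
F8 | step 8 | (5S,9R,10S)-15-(trimethylsilyloxy)labda-7,13E-dien-3-one | O=C1CC[C@@]2(C)[C@H](CC/C(C)=C/CO[Si](C)(C)C)C(C)=CC[C@@H]2C1(C)C
F0 | step 11 | none | none
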